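**Plan**

1. Retrosynthesis: after desilylation, the O5–C6 and C4–C3a bonds of the furofuranone are cut together. This removes C4H2–O5 as formaldehyde and leaves a C6–C3a bond, i.e. the cyclopropane-fused lactone 11 (a 3-oxabicyclo[3.1.0]hexan-2-one). The two cyclopropane bonds to C1 of 11 are then cut (carbene addition) to the Z-allylic diazoacetate 10, the ester to alcohol 8, and the carbinol–alkyne bond to aldehyde 2 and alkyne 5.
2. Forward: aldehyde and alkyne are joined, the alkyne is reduced to the Z-alkene and esterified to the diazoacetate. Lactone ring and cyclopropane arise together. The tetrahydrofuran ring then arises by insertion of formaldehyde into the cyclopropane while the lactone opens and re-closes. Desilylation ends the route.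
3. Enabling feature: in the target, C6 (benzylic) and C3a are both bonded to C6a, and C3a carries the benzylic C3–O2 bond of the lactone. A C6–C3a bond (ring C6a/C3a/C6) therefore makes C3–O2 a cyclopropylcarbinyl leaving group. Its ionisation passes the positive charge to C6, where the formaldehyde oxygen enters, and turns C3a into the styrene carbon that takes the CH2.
4. Stereochemistry: the carbinol centre (later C3) comes from a BINOL-controlled alkynylation. A(1,3) strain in the Z-alkene relays it to the three cyclopropane centres. In the key step C6a is kept, C6 is set by inversion, C3a by the cis ring fusion, and C3 is ionised and re-set with the aryl exo.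

Key step: step 8

Remark: the target SMILES corresponds to the (3S,3aR,6S,6aS) isomer in furo[3,4-c]furan-1-one numbering (cis-fused, both aryl groups on the convex face). This numbering is used for 13 and 14, and bicyclo[3.1.0]hexane numbering for 11.

**Route**

Step 1
Reactants: 1 vanillin
Product: 2 4-(tert-butyldimethylsilyloxy)-3-methoxybenzaldehyde
Conditions: TBSCl, imidazole, DMF, rt
Reagents that add atoms: tert-butyldimethylsilyl chloride, CC(C)(C)[Si](C)(C)Cl
Why: Standard phenol silylation; the aryl silyl ether should survive the organozinc, hydrogenation, carbene and Lewis-acid steps and leaves with fluoride at the end.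

Step 2
Reactants: 3 3,4-dihydroxybenzaldehyde
Product: 4 3,4-bis(tert-butyldimethylsilyloxy)benzaldehyde
Conditions: TBSCl (2.4 equiv), imidazole, DMF, rt
Reagents that add atoms: tert-butyldimethylsilyl chloride, CC(C)(C)[Si](C)(C)Cl
Why: Standard double silylation of a catechol, which blocks both phenols and tempers the donor strength of this ring.

Step 3
Reactants: 4 3,4-bis(tert-butyldimethylsilyloxy)benzaldehyde
Product: 5 4-ethynyl-1,2-bis(tert-butyldimethylsilyloxy)benzene
Conditions: Me3SiCHN2, LiN(iPr)2, THF, −78 °C to rt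
Reagents that add atoms: (trimethylsilyl)diazomethane, C[Si](C)(C)C=[N+]=[N-]
Why: Colvin rearrangement: the lithiated diazo reagent adds to the aldehyde, Peterson-type loss of silanolate and of N2 gives an alkylidene carbene, and a 1,2-hydrogen shift gives the terminal alkyne without the basic methanol that would cleave aryl silyl ethers.

Step 4
Reactants: 5 4-ethynyl-1,2-bis(tert-butyldimethylsilyloxy)benzene, 2 4-(tert-butyldimethylsilyloxy)-3-methoxybenzaldehyde
Product: 7 (1R)-3-[3,4-bis(tert-butyldimethylsilyloxy)phenyl]-1-[4-(tert-butyldimethylsilyloxy)-3-methoxyphenyl]prop-2-yn-1-ol, via ethylzinc acetylide 6 (not isolated)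
Conditions: 5 (2 equiv), Et2Zn, toluene, reflux; then (S)-BINOL (20 mol %), Ti(OiPr)4 (25 mol %), 2, Et2O, rt
Reagents that add atoms: none
Why: BINOL–Ti(OiPr)4-catalysed addition of an alkynylzinc to an aromatic aldehyde; (S)-BINOL is expected to direct the alkynyl group to the Si face, which gives the R carbinol because alkynyl outranks aryl.

Step 5
Reactants: 7 (1R)-3-[3,4-bis(tert-butyldimethylsilyloxy)phenyl]-1-[4-(tert-butyldimethylsilyloxy)-3-methoxyphenyl]prop-2-yn-1-ol
Product: 8 (1S,2Z)-3-[3,4-bis(tert-butyldimethylsilyloxy)phenyl]-1-[4-(tert-butyldimethylsilyloxy)-3-methoxyphenyl]prop-2-en-1-ol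
Conditions: H2 (1 atm), Pd/CaCO3 poisoned with Pb(OAc)2, quinoline, EtOAc, rt
Reagents that add atoms: none
Why: Lindlar-type syn semihydrogenation should give the Z-alkene; the carbinol centre is untouched and its descriptor changes from R to S only because aryl now outranks the alkenyl carbon.

Step 6
Reactants: 8 (1S,2Z)-3-[3,4-bis(tert-butyldimethylsilyloxy)phenyl]-1-[4-(tert-butyldimethylsilyloxy)-3-methoxyphenyl]prop-2-en-1-ol
Product: 10 (1S,2Z)-3-[3,4-bis(tert-butyldimethylsilyloxy)phenyl]-1-[4-(tert-butyldimethylsilyloxy)-3-methoxyphenyl]prop-2-en-1-yl 2-diazoacetate, via glyoxylate tosylhydrazone ester 9 (not isolated)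
Conditions: TsNHN=CHCOCl, PhNMe2, CH2Cl2, 0 °C; then Et3N, 0 °C to rt
Reagents that add atoms: glyoxylic acid chloride p-toluenesulfonylhydrazone, Cc1ccc(cc1)S(=O)(=O)N/N=C/C(Cl)=O
Why: Acylation by the hydrazone acid chloride followed by Bamford–Stevens-type loss of sulfinate from the ester is the standard one-flask diazoacetylation of allylic alcohols and should stay cold and buffered enough to leave the Z-alkene and the benzylic ester in place.

Step 7
Reactants: 10 (1S,2Z)-3-[3,4-bis(tert-butyldimethylsilyloxy)phenyl]-1-[4-(tert-butyldimethylsilyloxy)-3-methoxyphenyl]prop-2-en-1-yl 2-diazoacetate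
Product: 11 (1R,4S,5S,6R)-6-[3,4-bis(tert-butyldimethylsilyloxy)phenyl]-4-[4-(tert-butyldimethylsilyloxy)-3-methoxyphenyl]-3-oxabicyclo[3.1.0]hexan-2-one (aryl on C6 endo, aryl on C4 anti to the cyclopropane)
Conditions: Rh2(5S-MEPY)4 [dirhodium tetrakis(methyl (5S)-2-oxopyrrolidine-5-carboxylate)] (1 mol %), CH2Cl2, 40 °C, slow addition of 10
Reagents that add atoms: none
Why: Dirhodium carboxamidate-catalysed intramolecular cyclopropanation of a Z-allylic diazoacetate, stereospecific in the alkene (C6 aryl endo); A(1,3) strain holds the carbinol hydrogen in the alkene plane, so the tethered carbene should reach the face that puts the C4 aryl anti to the new ring and fixes C1, C5 and C6, and this catalyst enantiomer is expected to favour the same face.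

Step 8
Reactants: 11 (1R,4S,5S,6R)-6-[3,4-bis(tert-butyldimethylsilyloxy)phenyl]-4-[4-(tert-butyldimethylsilyloxy)-3-methoxyphenyl]-3-oxabicyclo[3.1.0]hexan-2-one
Product: 13 (3S,3aR,6S,6aS)-6-[3,4-bis(tert-butyldimethylsilyloxy)phenyl]-3-[4-(tert-butyldimethylsilyloxy)-3-methoxyphenyl]tetrahydro-1H,3H-furo[3,4-c]furan-1-one, via oxocarbenium silyl ester 12 (not isolated)
Conditions: (CH2O)n (5 equiv), Me3SiOTf (0.2 equiv), 4 Å MS, CH2Cl2, −40 to 0 °C
Reagents that add atoms: formaldehyde (from paraformaldehyde), C=O
Why: Proposed new method: Me3SiOTf silylates the lactone carbonyl of 11 and the benzylic, cyclopropylcarbinylic C4–O3 bond ionises; the cation opens the C5–C6 bond as the formaldehyde oxygen attacks the aryl-bearing C6 with inversion (the E-styrene results because the C4 aryl already lies anti to the ring), the oxocarbenium ion 12 is attacked by the styrene carbon (old C5), and the silyl carboxylate captures the benzylic cation and releases Me3SiOTf. The closest known reaction types are the cyclopropylcarbinyl-to-homoallyl opening by an external nucleophile (as in the Julia homoallyl bromide synthesis), the Lewis-acid [3+2] annulation of donor–acceptor cyclopropanes with aldehydes (aldehyde oxygen attacks the donor carbon with inversion), and Prins cyclisations ended by an internal carboxylate. The tetrahydrofuran closes by 5-exo-trig attack of the oxocarbenium carbon on the styrene, and the lactone re-closes as a five-membered ring by collapse of the carboxylate onto the C3 cation, a net anti addition across the E-alkene. In 13, C6 is set by the inversion at the cis-cyclopropane carbon (a Curtin–Hammett preference for a 2,3-trans tetrahydrofuran points the same way if the opening is more SN1-like), C3a by the C6a tether that lets only the cis-fused lactone close, C3 by the anti capture that places the aryl exo, and C6a is carried over unchanged. The step needs C–O ionisation instead of donor–acceptor cleavage of C1–C6, and opening toward C6 instead of C1; the far better leaving group (silyl carboxylate against an ester enolate), the double stabilisation of the first cation, and an aryl on C6 against a carbonyl on C1 should secure both.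

Step 9
Reactants: 13 (3S,3aR,6S,6aS)-6-[3,4-bis(tert-butyldimethylsilyloxy)phenyl]-3-[4-(tert-butyldimethylsilyloxy)-3-methoxyphenyl]tetrahydro-1H,3H-furo[3,4-c]furan-1-one
Product: 14 (3S,3aR,6S,6aS)-6-(3,4-dihydroxyphenyl)-3-(4-hydroxy-3-methoxyphenyl)tetrahydro-1H,3H-furo[3,4-c]furan-1-one
Conditions: Bu4NF (3.3 equiv), AcOH (3.3 equiv), THF, 0 °C to rt
Reagents that add atoms: none
Why: Fluoride cleavage of aryl silyl ethers, buffered with acetic acid so that the catechol, the lactone and the two benzylic C–O bonds should not be exposed to base or strong acid.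

**Compound list**

1 | vanillin (4-hydroxy-3-methoxybenzaldehyde) | COc1cc(C=O)ccc1O | starting material
2 | 4-(tert-butyldimethylsilyloxy)-3-methoxybenzaldehyde | COc1cc(C=O)ccc1O[Si](C)(C)C(C)(C)C | intermediate
3 | 3,4-dihydroxybenzaldehyde | O=Cc1ccc(O)c(O)c1 | starting material
4 | 3,4-bis(tert-butyldimethylsilyloxy)benzaldehyde | O=Cc1ccc(O[Si](C)(C)C(C)(C)C)c(O[Si](C)(C)C(C)(C)C)c1 | intermediate
5 | 4-ethynyl-1,2-bis(tert-butyldimethylsilyloxy)benzene | C#Cc1ccc(O[Si](C)(C)C(C)(C)C)c(O[Si](C)(C)C(C)(C)C)c1 | intermediate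
6 | ethyl{[3,4-bis(tert-butyldimethylsilyloxy)phenyl]ethynyl}zinc (not isolated) | CC[Zn]C#Cc1ccc(O[Si](C)(C)C(C)(C)C)c(O[Si](C)(C)C(C)(C)C)c1 | intermediate
7 | (1R)-3-[3,4-bis(tert-butyldimethylsilyloxy)phenyl]-1-[4-(tert-butyldimethylsilyloxy)-3-methoxyphenyl]prop-2-yn-1-ol | COc1cc([C@@H](O)C#Cc2ccc(O[Si](C)(C)C(C)(C)C)c(O[Si](C)(C)C(C)(C)C)c2)ccc1O[Si](C)(C)C(C)(C)C | intermediate
8 | (1S,2Z)-3-[3,4-bis(tert-butyldimethylsilyloxy)phenyl]-1-[4-(tert-butyldimethylsilyloxy)-3-methoxyphenyl]prop-2-en-1-ol | COc1cc([C@@H](O)/C=C\c2ccc(O[Si](C)(C)C(C)(C)C)c(O[Si](C)(C)C(C)(C)C)c2)ccc1O[Si](C)(C)C(C)(C)C | intermediate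
9 | (1S,2Z)-3-[3,4-bis(tert-butyldimethylsilyloxy)phenyl]-1-[4-(tert-butyldimethylsilyloxy)-3-methoxyphenyl]prop-2-en-1-yl (2E)-2-(tosylhydrazinylidene)acetate (not isolated) | COc1cc([C@@H](OC(=O)/C=N/NS(=O)(=O)c2ccc(C)cc2)/C=C\c2ccc(O[Si](C)(C)C(C)(C)C)c(O[Si](C)(C)C(C)(C)C)c2)ccc1O[Si](C)(C)C(C)(C)C | intermediate
10 | (1S,2Z)-3-[3,4-bis(tert-butyldimethylsilyloxy)phenyl]-1-[4-(tert-butyldimethylsilyloxy)-3-methoxyphenyl]prop-2-en-1-yl 2-diazoacetate | COc1cc([C@@H](OC(=O)C=[N+]=[N-])/C=C\c2ccc(O[Si](C)(C)C(C)(C)C)c(O[Si](C)(C)C(C)(C)C)c2)ccc1O[Si](C)(C)C(C)(C)C | intermediate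
11 | (1R,4S,5S,6R)-6-[3,4-bis(tert-butyldimethylsilyloxy)phenyl]-4-[4-(tert-butyldimethylsilyloxy)-3-methoxyphenyl]-3-oxabicyclo[3.1.0]hexan-2-one | O=C1O[C@H](c2ccc(O[Si](C)(C)C(C)(C)C)c(OC)c2)[C@H]2[C@@H](c3ccc(O[Si](C)(C)C(C)(C)C)c(O[Si](C)(C)C(C)(C)C)c3)[C@@H]12 | intermediate
12 | methylidene{(1S,2S,3E)-1-[3,4-bis(tert-butyldimethylsilyloxy)phenyl]-4-[4-(tert-butyldimethylsilyloxy)-3-methoxyphenyl]-2-[(trimethylsilyloxy)carbonyl]but-3-en-1-yl}oxonium triflate (not isolated) | C=[O+][C@H](c1ccc(O[Si](C)(C)C(C)(C)C)c(O[Si](C)(C)C(C)(C)C)c1)[C@@H](C(=O)O[Si](C)(C)C)/C=C/c1ccc(O[Si](C)(C)C(C)(C)C)c(OC)c1.[O-]S(=O)(=O)C(F)(F)F | intermediate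
13 | (3S,3aR,6S,6aS)-6-[3,4-bis(tert-butyldimethylsilyloxy)phenyl]-3-[4-(tert-butyldimethylsilyloxy)-3-methoxyphenyl]tetrahydro-1H,3H-furo[3,4-c]furan-1-one | COc1cc([C@H]2OC(=O)[C@H]3[C@@H]2CO[C@@H]3c2ccc(O[Si](C)(C)C(C)(C)C)c(O[Si](C)(C)C(C)(C)C)c2)ccc1O[Si](C)(C)C(C)(C)C | intermediate
14 | (3S,3aR,6S,6aS)-6-(3,4-dihydroxyphenyl)-3-(4-hydroxy-3-methoxyphenyl)tetrahydro-1H,3H-furo[3,4-c]furan-1-one | COc1cc([C@H]2OC(=O)[C@H]3[C@@H]2CO[C@@H]3c2ccc(O)c(O)c2)ccc1O | target

**Count and risks**

Total steps: 9. Longest linear sequence: 8 steps (3 → 4 → 5 → 7 → 8 → 10 → 11 → 13 → 14).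

Steps most likely to fail:

1. Step 8 (proposed new method). Formaldehyde may be too weak a nucleophile to intercept the ring-opened cation before it loses the proton on C1 (elimination) or before the electron-rich arenes are hydroxymethylated. The opening may lose stereospecificity at C6. Donor–acceptor cleavage of C1–C6 may compete and invert the regiochemistry of the insertion. Fallback with known chemistry, from 11 back to 13: the event is split into two operations. Solvolytic cyclopropylcarbinyl-to-homoallyl rearrangement of 11 with water as the nucleophile (catalytic HClO4 in aqueous dioxane) should give (2S,3E)-2-{(S)-[3,4-bis(tert-butyldimethylsilyloxy)phenyl](hydroxy)methyl}-4-[4-(tert-butyldimethylsilyloxy)-3-methoxyphenyl]but-3-enoic acid F1. A conventional Prins cyclisation of this homoallylic alcohol with paraformaldehyde and BF3·OEt2 in CH2Cl2 at low temperature should then return 13: the hemiacetal-derived oxocarbenium ion closes 5-exo onto the styrene and the free carboxylic acid captures the benzylic cation. In this variant the ring oxygen comes from water, not from formaldehyde.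

2. Step 6. The ester being formed is both benzylic (para-silyloxy aryl) and allylic, so ionisation with allylic transposition, Z-to-E isomerisation, or chloride substitution may occur while amine hydrochloride is present. Fallback, from 8 back to 10, under basic conditions only: acetoacetylation with diketene and catalytic DMAP should give the 3-oxobutanoate F2; Regitz diazo transfer (MsN3, Et3N, MeCN) should give the 2-diazo-3-oxobutanoate F3; deacetylation with LiOH in aqueous MeCN should give 10.

3. Step 4. This is the only source of absolute configuration. Poor facial selectivity, or sluggish addition of the bulky alkynylzinc to an electron-rich aldehyde, would carry through to the target. Fallback, from 7 of insufficient enantiopurity back to 7: the stereocentre is set by asymmetric reduction instead of asymmetric C–C bond formation. Oxidation with MnO2 in CH2Cl2 should give 3-[3,4-bis(tert-butyldimethylsilyloxy)phenyl]-1-[4-(tert-butyldimethylsilyloxy)-3-methoxyphenyl]prop-2-yn-1-one F4. Corey–Bakshi–Shibata reduction with the (R)-methyl oxazaborolidine and catecholborane at −78 °C, in which the alkynyl group acts as the smaller substituent, should return (R)-7.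

**Further compounds**

F1 | step 8 | (2S,3E)-2-{(S)-[3,4-bis(tert-butyldimethylsilyloxy)phenyl](hydroxy)methyl}-4-[4-(tert-butyldimethylsilyloxy)-3-methoxyphenyl]but-3-enoic acid | OC(=O)[C@H]([C@H](O)c1ccc(O[Si](C)(C)C(C)(C)C)c(O[Si](C)(C)C(C)(C)C)c1)/C=C/c1ccc(O[Si](C)(C)C(C)(C)C)c(OC)c1
F2 | step 6 | (1S,2Z)-3-[3,4-bis(tert-butyldimethylsilyloxy)phenyl]-1-[4-(tert-butyldimethylsilyloxy)-3-methoxyphenyl]prop-2-en-1-yl 3-oxobutanoate | COc1cc([C@@H](OC(=O)CC(C)=O)/C=C\c2ccc(O[Si](C)(C)C(C)(C)C)c(O[Si](C)(C)C(C)(C)C)c2)ccc1O[Si](C)(C)C(C)(C)C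
F3 | step 6 | (1S,2Z)-3-[3,4-bis(tert-butyldimethylsilyloxy)phenyl]-1-[4-(tert-butyldimethylsilyloxy)-3-methoxyphenyl]prop-2-en-1-yl 2-diazo-3-oxobutanoate | COc1cc([C@@H](OC(=O)C(=[N+]=[N-])C(C)=O)/C=C\c2ccc(O[Si](C)(C)C(C)(C)C)c(O[Si](C)(C)C(C)(C)C)c2)ccc1O[Si](C)(C)C(C)(C)C
F4 | step 4 | 3-[3,4-bis(tert-butyldimethylsilyloxy)phenyl]-1-[4-(tert-butyldimethylsilyloxy)-3-methoxyphenyl]prop-2-yn-1-one | COc1cc(C(=O)C#Cc2ccc(O[Si](C)(C)C(C)(C)C)c(O[Si](C)(C)C(C)(C)C)c2)ccc1O[Si](C)(C)C(C)(C)C
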